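Cuts, in retrosynthetic order: (i) the C4–C8 interflavan bond, giving an upper-unit C4 cation and C8 of tri-O-benzyl-(−)-epiafzelechin; (ii) C3–OH and C2–H, back to an enol ether C2=C3 (hydroboration retron); (iii) the C2=C3 bond of the pyran ring, back to an aryl ester O1–C2(=O)Ar and a vinyl carbinol at C4; (iv) the ester C–O and the C4–vinyl bonds.
Enabling feature: O1 sits on arene carbon C8a and C4 on the adjacent C4a of the resorcinol A ring, so ester carbon C2 and vinyl carbon C3 are held ortho. Once C2=O is methylenated, the two olefins can close only to the six-membered C ring, which is then a benzo-fused 1-aryl glycal, O1–C2(Ar)=C3–C4(OSi).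
Forward order: esterify the phenol; Si-face vinylation of the aldehyde (C4 carbinol, silylated in the flask); methylenate the ester; close the C ring at C2=C3; hydroborate; acetylate; ionise C4 and arylate with C8 of the lower unit; deacetylate; hydrogenolyse.
Stereochemistry: the catalyst-set C4–O stereocentre is a temporary relay. It steers borane anti (setting C2 and C3, 2,3-trans) and then leaves as the nucleofuge. C4 is rebuilt trans to the participating C3 acetate. The lower-unit stereocentres come from (−)-epiafzelechin.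

Key step: step 4

Assumption: (−)-epiafzelechin is taken as a purchasable chiral-pool flavan-3-ol (sold as an isolated natural product). Any minor enantiomer of the upper unit left by step 2 would become a diastereomer in step 8 and be removed there.

Step 1
Reactants: 1 4-(benzyloxy)-2-hydroxybenzaldehyde; 2 4-(benzyloxy)benzoyl chloride
Product: 3 5-(benzyloxy)-2-formylphenyl 4-(benzyloxy)benzoate
Conditions: Et3N, DMAP (cat.), CH2Cl2, 0 °C to rt
Reagents that add atoms: none
Why: DMAP-catalysed acylation of the phenol by the aroyl chloride is a standard esterification that installs the O1–C2 bond with C2 at the carboxyl level and leaves the aldehyde untouched.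

Step 2
Reactants: 3 5-(benzyloxy)-2-formylphenyl 4-(benzyloxy)benzoate; 4 vinyl bromide
Product: 5 5-(benzyloxy)-2-[(1S)-1-(triethylsilyloxy)prop-2-en-1-yl]phenyl 4-(benzyloxy)benzoate
Conditions: CrCl2 (cat.), chiral oxazoline–sulfonamide ligand (cat., enantiomer for Si-face delivery), proton sponge, NiCl2·neocuproine (cat.), Mn, LiCl, Et3SiCl, MeCN, rt
Reagents that add atoms: chlorotriethylsilane, CC[Si](Cl)(CC)CC
Why: Catalytic asymmetric Nozaki–Hiyama–Kishi alkenylation: the vinylchromium(III) species adds only to the aldehyde (the aryl ester is inert), the chiral chromium complex directs vinyl transfer to the Si face to set the (S)-carbinol at C4, and Et3SiCl silylates the chromium alkoxide, which turns the metal over and blocks O-to-O migration of the neighbouring aroyl group.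

Step 3
Reactants: 5 5-(benzyloxy)-2-[(1S)-1-(triethylsilyloxy)prop-2-en-1-yl]phenyl 4-(benzyloxy)benzoate
Product: 6 1-[4-(benzyloxy)phenyl]vinyl 5-(benzyloxy)-2-[(1S)-1-(triethylsilyloxy)prop-2-en-1-yl]phenyl ether
Conditions: Tebbe reagent, pyridine, THF/toluene, −40 to 0 °C; aq NaOH quench; basic alumina
Reagents that add atoms: Tebbe reagent, C[Al](C)C[Ti](Cl)(C1C=CC=C1)C1C=CC=C1
Why: Tebbe methylenation (titanium methylidene [2+2]/cycloreversion on the ester carbonyl) is established for aryl benzoates and should turn C2=O into C2=CH2 under non-acidic conditions that leave the allylic silyl ether, the vinyl group and the C4 stereocentre alone.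

Step 4
Reactants: 6 1-[4-(benzyloxy)phenyl]vinyl 5-(benzyloxy)-2-[(1S)-1-(triethylsilyloxy)prop-2-en-1-yl]phenyl ether
Product: 7 (4S)-7-(benzyloxy)-2-[4-(benzyloxy)phenyl]-4-(triethylsilyloxy)-4H-chromene
Conditions: Grubbs second-generation catalyst (cat.), 1,4-benzoquinone (cat.), toluene (0.005 M), 60 °C, Ar sparge; Et3N-deactivated silica
Reagents that add atoms: none
Why: Ring-closing olefin metathesis: the ruthenium alkylidene loads onto the monosubstituted vinyl group at C3, adds intramolecularly across the 1,1-disubstituted enol ether C2=CH2 to a ruthenacyclobutane and cycloreverts to the C2=C3 enol ether and Ru=CH2, with ethylene leaving as gas. The closest known reaction type is RCM of ester-derived α-aryl enol ethers to 1-aryl glycals and of ortho-allyl aryl vinyl ethers to 4H-chromenes. The pyran ring O1–C2–C3–C4–C4a–C8a is closed as a six-membered ring with the new double bond endocyclic, by cycloaddition/cycloreversion at the metal and not by a polar attack, the two olefins being held ortho on the A ring. No stereocentre is formed; the allylic C4 stereocentre is not touched, and the step creates the planar enol ether whose two faces the C4 silyloxy group differentiates in step 5. The selectivity needed is initiation at the vinyl group and not at the enol ether, no double-bond migration, and no ionisation of the doubly activated C4–O bond to a flavylium ion; the 1,1-disubstituted, donor-substituted enol ether is slow to form a Fischer carbene, benzoquinone intercepts Ru–H, and the neutral aprotic medium together with the poor leaving-group ability of the silyloxy group keeps C4 intact.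

Step 5
Reactants: 7 (4S)-7-(benzyloxy)-2-[4-(benzyloxy)phenyl]-4-(triethylsilyloxy)-4H-chromene
Product: 9 (2R,3R,4R)-7-(benzyloxy)-2-[4-(benzyloxy)phenyl]-4-(triethylsilyloxy)chroman-3-ol, via chroman-3-ylborane 8 (not isolated)
Conditions: BH3·THF, THF, 0 °C to rt; then aq NaOH, 30% H2O2, 0 °C
Reagents that add atoms: borane–tetrahydrofuran, B.C1CCOC1; hydrogen peroxide, OO
Why: Hydroboration–oxidation of a 1-aryl-glycal-type enol ether: boron adds to C3 (β to O1 and to the aryl-bearing C2) and hydrogen to C2, syn and from the face opposite the C4 silyloxy group, and oxidation with retention should give the 2,3-trans-3,4-trans alcohol, so C2 and C3 are both set by the C4 stereocentre.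

Step 6
Reactants: 9 (2R,3R,4R)-7-(benzyloxy)-2-[4-(benzyloxy)phenyl]-4-(triethylsilyloxy)chroman-3-ol
Product: 10 (2R,3R,4R)-7-(benzyloxy)-2-[4-(benzyloxy)phenyl]-4-(triethylsilyloxy)chroman-3-yl acetate
Conditions: Ac2O, pyridine, DMAP (cat.), CH2Cl2, rt
Reagents that add atoms: acetic anhydride, CC(=O)OC(C)=O
Why: Standard DMAP-catalysed acetylation of the secondary alcohol puts a participating group on C3 for the coupling and touches no stereocentre.

Step 7
Reactants: 11 (−)-epiafzelechin
Product: 12 (2R,3R)-5,7-bis(benzyloxy)-2-[4-(benzyloxy)phenyl]chroman-3-ol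
Conditions: BnBr, K2CO3, DMF, 0 °C to rt
Reagents that add atoms: benzyl bromide, BrCc1ccccc1
Why: Williamson etherification with a weak base alkylates only the three phenolic hydroxyls (K2CO3 does not deprotonate the aliphatic 3-OH) and does not involve the two stereocentres.

Step 8
Reactants: 10 (2R,3R,4R)-7-(benzyloxy)-2-[4-(benzyloxy)phenyl]-4-(triethylsilyloxy)chroman-3-yl acetate; 12 (2R,3R)-5,7-bis(benzyloxy)-2-[4-(benzyloxy)phenyl]chroman-3-ol (excess, recovered)
Product: 13 (2R,3S,4S)-7-(benzyloxy)-2-[4-(benzyloxy)phenyl]-4-{(2R,3R)-5,7-bis(benzyloxy)-2-[4-(benzyloxy)phenyl]-3-hydroxychroman-8-yl}chroman-3-yl acetate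
Conditions: TMSOTf (sub-stoichiometric), 4 Å MS, CH2Cl2, −40 to −20 °C; Et3N quench
Reagents that add atoms: none
Why: Lewis-acid-mediated flavan-4-yl cation Friedel–Crafts coupling, the standard interflavan bond formation: silylation of the C4 silyloxy oxygen ionises the benzylic C4–O bond (cation stabilised by the para benzyloxy group and ortho O1), the C3 acetate bridges the cation on its own face as an acetoxonium ion, and C8 of the phloroglucinol-type ring of 12, the position that reacts preferentially in 5,7-di-O-benzyl flavan-3-ols, attacks from the opposite face to give the 3,4-trans (4α→8) bond.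

Step 9
Reactants: 13 (2R,3S,4S)-7-(benzyloxy)-2-[4-(benzyloxy)phenyl]-4-{(2R,3R)-5,7-bis(benzyloxy)-2-[4-(benzyloxy)phenyl]-3-hydroxychroman-8-yl}chroman-3-yl acetate
Product: 14 (2R,3S,4S)-7-(benzyloxy)-2-[4-(benzyloxy)phenyl]-4-{(2R,3R)-5,7-bis(benzyloxy)-2-[4-(benzyloxy)phenyl]-3-hydroxychroman-8-yl}chroman-3-ol
Conditions: K2CO3, MeOH/THF, rt
Reagents that add atoms: none
Why: Base-catalysed transesterification (methanolysis of the acetate) frees the C3 hydroxyl without affecting benzyl ethers, the interflavan bond or any stereocentre, since no phenol is free to open a quinone-methide epimerisation path.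

Step 10
Reactants: 14 (2R,3S,4S)-7-(benzyloxy)-2-[4-(benzyloxy)phenyl]-4-{(2R,3R)-5,7-bis(benzyloxy)-2-[4-(benzyloxy)phenyl]-3-hydroxychroman-8-yl}chroman-3-ol
Product: 15 (2R,3S,4S)-2-(4-hydroxyphenyl)-4-[(2R,3R)-3,5,7-trihydroxy-2-(4-hydroxyphenyl)chroman-8-yl]chroman-3,7-diol
Conditions: H2 (1 atm), Pd(OH)2/C, THF/MeOH/H2O, rt
Reagents that add atoms: none
Why: Hydrogenolysis of the five benzyl ethers over Pearlman's catalyst is the standard final deprotection of proanthocyanidins and should leave the C4–C8 bond, the pyran C–O bonds and all five stereocentres intact.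

Compound list
1 | 4-(benzyloxy)-2-hydroxybenzaldehyde | O=Cc1ccc(OCc2ccccc2)cc1O | starting material
2 | 4-(benzyloxy)benzoyl chloride | O=C(Cl)c1ccc(OCc2ccccc2)cc1 | starting material
3 | 5-(benzyloxy)-2-formylphenyl 4-(benzyloxy)benzoate | O=Cc1ccc(OCc2ccccc2)cc1OC(=O)c1ccc(OCc2ccccc2)cc1 | intermediate
4 | vinyl bromide (bromoethene) | C=CBr | starting material
5 | 5-(benzyloxy)-2-[(1S)-1-(triethylsilyloxy)prop-2-en-1-yl]phenyl 4-(benzyloxy)benzoate | C=C[C@H](O[Si](CC)(CC)CC)c1ccc(OCc2ccccc2)cc1OC(=O)c1ccc(OCc2ccccc2)cc1 | intermediate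
6 | 1-[4-(benzyloxy)phenyl]vinyl 5-(benzyloxy)-2-[(1S)-1-(triethylsilyloxy)prop-2-en-1-yl]phenyl ether | C=C[C@H](O[Si](CC)(CC)CC)c1ccc(OCc2ccccc2)cc1OC(=C)c1ccc(OCc2ccccc2)cc1 | intermediate
7 | (4S)-7-(benzyloxy)-2-[4-(benzyloxy)phenyl]-4-(triethylsilyloxy)-4H-chromene | c1ccccc1COc1ccc(cc1)C1=C[C@H](O[Si](CC)(CC)CC)c2ccc(OCc3ccccc3)cc2O1 | intermediate
8 | 2,3-trans-3,4-trans-[7-(benzyloxy)-2-(4-benzyloxyphenyl)-4-(triethylsilyloxy)chroman-3-yl]borane (boron anti to the C4 silyloxy group, syn to H-2) | c1ccccc1COc1ccc([C@H]2Oc3cc(OCc4ccccc4)ccc3[C@@H](O[Si](CC)(CC)CC)[C@@H]2B)cc1 | intermediate (not isolated)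
9 | (2R,3R,4R)-7-(benzyloxy)-2-[4-(benzyloxy)phenyl]-4-(triethylsilyloxy)chroman-3-ol (2,3-trans-3,4-trans) | c1ccccc1COc1ccc([C@H]2Oc3cc(OCc4ccccc4)ccc3[C@@H](O[Si](CC)(CC)CC)[C@@H]2O)cc1 | intermediate
10 | (2R,3R,4R)-7-(benzyloxy)-2-[4-(benzyloxy)phenyl]-4-(triethylsilyloxy)chroman-3-yl acetate | c1ccccc1COc1ccc([C@H]2Oc3cc(OCc4ccccc4)ccc3[C@@H](O[Si](CC)(CC)CC)[C@@H]2OC(C)=O)cc1 | intermediate
11 | (−)-epiafzelechin, (2R,3R)-2-(4-hydroxyphenyl)chroman-3,5,7-triol | Oc1cc(O)c2c(c1)O[C@H](c1ccc(O)cc1)[C@H](O)C2 | starting material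
12 | (2R,3R)-5,7-bis(benzyloxy)-2-[4-(benzyloxy)phenyl]chroman-3-ol | O(Cc1ccccc1)c1cc(OCc3ccccc3)c2c(c1)O[C@H](c1ccc(OCc3ccccc3)cc1)[C@H](O)C2 | intermediate
13 | (2R,3S,4S)-7-(benzyloxy)-2-[4-(benzyloxy)phenyl]-4-{(2R,3R)-5,7-bis(benzyloxy)-2-[4-(benzyloxy)phenyl]-3-hydroxychroman-8-yl}chroman-3-yl acetate | O(Cc1ccccc1)c1ccc([C@H]2Oc3cc(OCc4ccccc4)ccc3[C@@H](c3c(OCc4ccccc4)cc(OCc4ccccc4)c4c3O[C@H](c3ccc(OCc5ccccc5)cc3)[C@H](O)C4)[C@@H]2OC(C)=O)cc1 | intermediate
14 | (2R,3S,4S)-7-(benzyloxy)-2-[4-(benzyloxy)phenyl]-4-{(2R,3R)-5,7-bis(benzyloxy)-2-[4-(benzyloxy)phenyl]-3-hydroxychroman-8-yl}chroman-3-ol | O(Cc1ccccc1)c1ccc([C@H]2Oc3cc(OCc4ccccc4)ccc3[C@@H](c3c(OCc4ccccc4)cc(OCc4ccccc4)c4c3O[C@H](c3ccc(OCc5ccccc5)cc3)[C@H](O)C4)[C@@H]2O)cc1 | intermediate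
15 | (2R,3S,4S)-2-(4-hydroxyphenyl)-4-[(2R,3R)-3,5,7-trihydroxy-2-(4-hydroxyphenyl)chroman-8-yl]chroman-3,7-diol (2,3-trans-3,4-trans upper unit, 2,3-cis lower unit, 4α→8) | Oc1ccc([C@H]2Oc3cc(O)ccc3[C@@H](c3c(O)cc(O)c4c3O[C@H](c3ccc(O)cc3)[C@H](O)C4)[C@@H]2O)cc1 | target

Total step count: 10
Longest linear sequence: 9 steps (steps 1–6 and 8–10, from 1); step 7 is the one-step side branch.

Steps most likely to fail

Step 2. What may go wrong: weak facial discrimination in the vinyl transfer to the ortho-acyloxy aryl aldehyde, pinacol-type reductive dimerisation of the aromatic aldehyde at the reducing metal, or O-to-O shift of the aroyl group if silylation lags behind addition. Fallback (kinetic resolution in place of asymmetric C–C bond formation, with the ester put on last): it sets out from 1 and comes back to the route at 5. Allylation of the phenol (allyl bromide, K2CO3, DMF) would give 2-(allyloxy)-4-(benzyloxy)benzaldehyde F1. Vinylmagnesium bromide (THF, −78 °C) would give the racemic carbinol rac-1-[2-(allyloxy)-4-(benzyloxy)phenyl]prop-2-en-1-ol F2. Immobilised Candida antarctica lipase B with vinyl acetate (MTBE, rt) should acetylate the (R)-enantiomer, as is usual for 1-aryl carbinols, to (1R)-1-[2-(allyloxy)-4-(benzyloxy)phenyl]prop-2-en-1-yl acetate F4 and leave (1S)-1-[2-(allyloxy)-4-(benzyloxy)phenyl]prop-2-en-1-ol F3. Et3SiCl/imidazole would give {(1S)-1-[2-(allyloxy)-4-(benzyloxy)phenyl]prop-2-en-1-yloxy}triethylsilane F5. Pd(PPh3)4/morpholine would remove the O-allyl group to give 5-(benzyloxy)-2-[(1S)-1-(triethylsilyloxy)prop-2-en-1-yl]phenol F6. Acylation of F6 with 2 (Et3N, DMAP, CH2Cl2) returns 5.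

Step 4. What may go wrong: slow ring closure onto the hindered α-aryl enol ether, diversion of ruthenium into an unreactive Fischer carbene, double-bond migration, or ionisation of the C4–O bond to a flavylium ion on heating or on silica. Fallback (titanium carbonyl olefination instead of ruthenium olefin metathesis): it sets out from 5 and comes back at 7, bypassing 6. A titanium ethylidene reagent (TiCl4, TMEDA, Zn, PbCl2 cat., CH3CHBr2, THF/CH2Cl2, 65 °C) should effect an olefinic-ester cyclisation: the ethylidene exchanges with the vinyl group, and the resulting titanium alkylidene at C3 olefinates the ester carbonyl at C2 in the TMEDA-buffered medium. No new compound arises.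

Step 8. What may go wrong: incomplete ionisation of the C4 silyl ether, self-condensation of the cation with the resorcinol ring of a second upper unit, or loss of positional (C6 against C8) and facial control if the temperature has to be raised. Fallback (isolable thio donor with soft, thiophilic activation): it sets out from 10 and comes back at 13. Excess thiophenol with BF3·OEt2 (CH2Cl2, −20 °C) would trap the cation as (2R,3R,4R)-7-(benzyloxy)-2-[4-(benzyloxy)phenyl]-4-(phenylsulfanyl)chroman-3-yl acetate F7, which can be purified. Activation with AgBF4 (THF, 0 °C) in the presence of 12 then forms the C4–C8 bond under near-neutral conditions, with the same acetate participation, to give 13.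

Further compounds
F1 | step 2 | 2-(allyloxy)-4-(benzyloxy)benzaldehyde | C=CCOc1cc(OCc2ccccc2)ccc1C=O
F2 | step 2 | rac-1-[2-(allyloxy)-4-(benzyloxy)phenyl]prop-2-en-1-ol | C=CCOc1cc(OCc2ccccc2)ccc1C(O)C=C
F3 | step 2 | (1S)-1-[2-(allyloxy)-4-(benzyloxy)phenyl]prop-2-en-1-ol | C=C[C@H](O)c1ccc(OCc2ccccc2)cc1OCC=C
F4 | step 2 | (1R)-1-[2-(allyloxy)-4-(benzyloxy)phenyl]prop-2-en-1-yl acetate | C=C[C@@H](OC(C)=O)c1ccc(OCc2ccccc2)cc1OCC=C
F5 | step 2 | {(1S)-1-[2-(allyloxy)-4-(benzyloxy)phenyl]prop-2-en-1-yloxy}triethylsilane | C=C[C@H](O[Si](CC)(CC)CC)c1ccc(OCc2ccccc2)cc1OCC=C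
F6 | step 2 | 5-(benzyloxy)-2-[(1S)-1-(triethylsilyloxy)prop-2-en-1-yl]phenol | C=C[C@H](O[Si](CC)(CC)CC)c1ccc(OCc2ccccc2)cc1O
F0 | step 4 | none | none
F7 | step 8 | (2R,3R,4R)-7-(benzyloxy)-2-[4-(benzyloxy)phenyl]-4-(phenylsulfanyl)chroman-3-yl acetate (2,3-trans-3,4-trans) | c1ccccc1COc1ccc([C@H]2Oc3cc(OCc4ccccc4)ccc3[C@@H](Sc3ccccc3)[C@@H]2OC(C)=O)cc1
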